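**Retrosynthetic overview**
1. Target ⇒ (quinone reduction, sixfold OH-directed bromination, O-demethylation) 2,5-bis(2-bromo-4-methoxyphenoxy)-1,4-benzoquinone. The one Br per outer ring that no free OH could direct (ortho to the ether O) is bought in.
2. Key disconnection: both C(OAr)–C(=O) bonds of central ring B are cut. This gives two identical C3 units, each a β-lithio-β-aryloxyacrylate (β-acylvinyl/masked acyl anion at the normally electrophilic β-carbon) that also carries the ester acceptor. Head-to-tail cyclodimerisation makes both C–C bonds and fixes the 2,5-pattern.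
3. C3 unit ⇒ oxa-Michael addition of 2-bromo-4-methoxyphenol to ethyl propiolate, so both ether C–O bonds exist before ring B does.
4. Ring order: rings A and C come intact from the phenol, and ring B is the only ring formed (step 2).

Assumption: the target has no stereocentre and no configurationally stable axis, so it is achiral and no enantiomer has to be selected. The only stereochemical element in the route is the E geometry of the enol-ether alkene.

**Step 1**
Reactants: 1 2-bromo-4-methoxyphenol; 2 ethyl propiolate
Product: 3 ethyl (E)-3-(2-bromo-4-methoxyphenoxy)acrylate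
Conditions: 1,4-diazabicyclo[2.2.2]octane (10 mol%), CH2Cl2, 0 °C to rt, 2 h
Reagents that add atoms: none
Why: Amine-catalysed oxa-Michael addition of a phenol to an ynoate, in which the phenoxide adds to the β-carbon and protonation of the allenolate gives the favoured E enol ether, whose β-H lies cis to CO2Et as the next step needs; no stereocentre is formed.

**Step 2**
Reactants: 3 ethyl (E)-3-(2-bromo-4-methoxyphenoxy)acrylate (two molecules per product)
Product: 6 2,5-bis(2-bromo-4-methoxyphenoxy)benzene-1,4-diol, via vinyllithium 4 (not isolated), via quinone 5 (not isolated)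
Conditions: 3 added to LiN(iPr)2 (1.1 equiv, commercial solution), THF, −100 °C, 30 min, then −100 to −70 °C, 2 h; AcOH (3 equiv), THF, −78 °C; aq Na2S2O4, EtOAc, rt, N2
Reagents that add atoms: none
Why: Proposed new method: LiN(iPr)2 removes the β-H of 3, which is acidified by the aryloxy oxygen and lies cis to the chelating ester carbonyl, to give the configurationally stable vinyllithium 4, a β-acylvinyl (masked acyl) anion whose normally electrophilic β-carbon is now the nucleophile, and on warming two molecules of 4 acylate each other head to tail at the ester carbons (intermolecular addition–elimination, then a 6-exo-trig closure allowed by the cis geometry, 2 LiOEt lost), so that two pairs of normally electrophilic carbons are joined, ring B is closed with the 2,5-diaryloxy pattern fixed, and quinone 5 is reduced to 6 by Na2S2O4 in the work-up; the closest known reaction types are the β-lithiation of (E)-β-alkoxyacrylates with addition to carbonyl compounds (tetronate synthesis), whose known self-acylation above about −80 °C is used here on purpose, and the self-condensation of ortho-lithiated benzamides to anthraquinones; no stereocentre is formed.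

**Step 3**
Reactants: 6 2,5-bis(2-bromo-4-methoxyphenoxy)benzene-1,4-diol
Product: 7 2,5-bis(2-bromo-4-hydroxyphenoxy)benzene-1,4-diol
Conditions: BBr3 (6 equiv), CH2Cl2, −78 °C to rt, 12 h, Ar; degassed H2O, 0 °C
Reagents that add atoms: none
Why: Lewis-acid aryl methyl ether cleavage, in which BBr3 binds each OMe oxygen and bromide removes the methyl group by SN2 as MeBr, while the diaryl ether bonds (no sp3 carbon to attack), the aryl bromides and the borate-masked hydroquinone survive; no stereocentre is involved.

**Step 4**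
Reactants: 7 2,5-bis(2-bromo-4-hydroxyphenoxy)benzene-1,4-diol
Product: 9 2,5-dibromo-3,6-bis(2,3,5-tribromo-4-hydroxyphenoxy)benzene-1,4-diol, via octabromoquinone 8 (not isolated)
Conditions: Br2 (7.2 equiv), AcOH/CH2Cl2 1:1, 0 °C to rt, dark, 6 h; aq Na2S2O4, EtOAc, rt
Reagents that add atoms: bromine, BrBr
Why: Phenol-directed electrophilic aromatic bromination, in which each outer OH (para position blocked by the ether O) sends Br to its two free ortho carbons C3 and C5, ring B is brominated at its only two C–H positions and oxidised by the seventh equivalent of Br2 to quinone 8, and the reductive Na2S2O4 quench returns hydroquinone 9; no stereocentre is formed.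

**Compound list**
1 | 2-bromo-4-methoxyphenol | COc1ccc(O)c(Br)c1 | starting material
2 | ethyl propiolate (ethyl prop-2-ynoate) | C#CC(=O)OCC | starting material
3 | ethyl (E)-3-(2-bromo-4-methoxyphenoxy)acrylate | CCOC(=O)/C=C/Oc1ccc(OC)cc1Br | intermediate
4 | ethyl (E)-3-(2-bromo-4-methoxyphenoxy)-3-lithioacrylate (Li cis to CO2Et) | CCOC(=O)/C=C(\[Li])Oc1ccc(OC)cc1Br | intermediate
5 | 2,5-bis(2-bromo-4-methoxyphenoxy)cyclohexa-2,5-diene-1,4-dione | O=C1C=C(Oc2ccc(OC)cc2Br)C(=O)C=C1Oc1ccc(OC)cc1Br | intermediate
6 | 2,5-bis(2-bromo-4-methoxyphenoxy)benzene-1,4-diol | Oc1cc(Oc2ccc(OC)cc2Br)c(O)cc1Oc1ccc(OC)cc1Br | intermediate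
7 | 2,5-bis(2-bromo-4-hydroxyphenoxy)benzene-1,4-diol | Oc1cc(Oc2ccc(O)cc2Br)c(O)cc1Oc1ccc(O)cc1Br | intermediate
8 | 2,5-dibromo-3,6-bis(2,3,5-tribromo-4-hydroxyphenoxy)cyclohexa-2,5-diene-1,4-dione | O=C1C(Br)=C(Oc2cc(Br)c(O)c(Br)c2Br)C(=O)C(Br)=C1Oc1cc(Br)c(O)c(Br)c1Br | intermediate
9 | 2,5-dibromo-3,6-bis(2,3,5-tribromo-4-hydroxyphenoxy)benzene-1,4-diol (achiral) | Oc1c(Br)cc(Oc2c(O)c(Br)c(Oc3cc(Br)c(O)c(Br)c3Br)c(O)c2Br)c(Br)c1Br | target

**Total step count:** 4. **Longest linear sequence:** 4 (1 → 3 → 6 → 7 → 9).

**Steps most likely to fail**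

Highest risk, step 2. Four failure modes are foreseeable:
- Vinyllithium 4 can add to the divinyl ketone, or to quinone 5, as soon as these are released.
- LiOEt can exchange the aryloxy groups of 5.
- LiN(iPr)2 can attack the aryl C–H between Br and OMe, which gives an aryne on warming.
- 4 can lose LiOAr.

The fallback sets out from 3. It keeps the head-to-tail ring construction but hides the quinone until all carbanion is gone. Aminolysis of 3 with MeNH(OMe)·HCl and iPrMgCl (THF, −20 °C) gives (E)-3-(2-bromo-4-methoxyphenoxy)-N-methoxy-N-methylacrylamide F1. LiN(iPr)2 (THF, −100 °C) then gives (E)-3-(2-bromo-4-methoxyphenoxy)-3-lithio-N-methoxy-N-methylacrylamide F2. On warming to −40 °C this closes to dilithium 2,5-bis(2-bromo-4-methoxyphenoxy)-1,4-bis[methoxy(methyl)amino]cyclohexa-2,5-diene-1,4-diolate F3 (cis/trans mixture, both centres vanish on collapse). F3 is a doubly chelated tetrahedral intermediate that is neither electrophilic nor a source of alkoxide. Pouring into cold 1 M HCl collapses it to quinone 5, where the route is rejoined.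

Second risk, step 4. Seven equivalents of Br2 on a compound with four free phenols may attack ipso (para to an outer OH) and cleave ring A or C oxidatively. They may also leave hepta- and nonabromide mixtures that are hard to separate.

The fallback sets out from 5, isolated by leaving out the Na2S2O4 wash of step 2. It spreads the bromination over protected and free stages.
- Br2 (4.2 equiv, AcOH, rt to 40 °C) brominates ring B and, under OMe direction (ortho to OMe, para to the resident Br), one position of each outer ring. This gives 2,5-dibromo-3,6-bis(2,5-dibromo-4-methoxyphenoxy)cyclohexa-2,5-diene-1,4-dione F7.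
- Aq Na2S2O4 gives 2,5-dibromo-3,6-bis(2,5-dibromo-4-methoxyphenoxy)benzene-1,4-diol F8.
- BBr3 gives 2,5-dibromo-3,6-bis(2,5-dibromo-4-hydroxyphenoxy)benzene-1,4-diol F9.
- Only 3 equiv of Br2 are then needed, for the last ortho position of each outer phenol plus oxidation of ring B. This gives octabromoquinone 8, where the route is rejoined.

Third risk, step 3. Compounds 6 and 7 are electron-rich, air-sensitive hydroquinones, and their polyborates may precipitate before both methyl groups are lost.

The fallback sets out from 3 and moves the deprotection ahead of ring construction. BBr3 (2.2 equiv, CH2Cl2, −78 to 0 °C) on the small, soluble monomer gives ethyl (E)-3-(2-bromo-4-hydroxyphenoxy)acrylate F4. LiN(iPr)2 (2.2 equiv, THF, −100 °C) gives ethyl (E)-3-[2-bromo-4-(lithiooxy)phenoxy]-3-lithioacrylate F5, whose phenoxide also switches off lithiation of the aryl ring. Warming gives, by the same head-to-tail cyclodimerisation, 2,5-bis(2-bromo-4-hydroxyphenoxy)cyclohexa-2,5-diene-1,4-dione F6. The AcOH quench and Na2S2O4 work-up reduce F6 to 7, where the route is rejoined.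

**Further compounds**
F1 | step 2 | (E)-3-(2-bromo-4-methoxyphenoxy)-N-methoxy-N-methylacrylamide | CON(C)C(=O)/C=C/Oc1ccc(OC)cc1Br
F2 | step 2 | (E)-3-(2-bromo-4-methoxyphenoxy)-3-lithio-N-methoxy-N-methylacrylamide (Li cis to the amide carbonyl) | CON(C)C(=O)/C=C(\[Li])Oc1ccc(OC)cc1Br
F3 | step 2 | dilithium 2,5-bis(2-bromo-4-methoxyphenoxy)-1,4-bis[methoxy(methyl)amino]cyclohexa-2,5-diene-1,4-diolate (cis/trans mixture) | [Li]OC1(N(C)OC)C=C(Oc2ccc(OC)cc2Br)C(O[Li])(N(C)OC)C=C1Oc1ccc(OC)cc1Br
F4 | step 3 | ethyl (E)-3-(2-bromo-4-hydroxyphenoxy)acrylate | CCOC(=O)/C=C/Oc1ccc(O)cc1Br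
F5 | step 3 | ethyl (E)-3-[2-bromo-4-(lithiooxy)phenoxy]-3-lithioacrylate (C–Li cis to CO2Et) | CCOC(=O)/C=C(\[Li])Oc1ccc(O[Li])cc1Br
F6 | step 3 | 2,5-bis(2-bromo-4-hydroxyphenoxy)cyclohexa-2,5-diene-1,4-dione | O=C1C=C(Oc2ccc(O)cc2Br)C(=O)C=C1Oc1ccc(O)cc1Br
F7 | step 4 | 2,5-dibromo-3,6-bis(2,5-dibromo-4-methoxyphenoxy)cyclohexa-2,5-diene-1,4-dione | O=C1C(Br)=C(Oc2cc(Br)c(OC)cc2Br)C(=O)C(Br)=C1Oc1cc(Br)c(OC)cc1Br
F8 | step 4 | 2,5-dibromo-3,6-bis(2,5-dibromo-4-methoxyphenoxy)benzene-1,4-diol | Oc1c(Br)c(Oc2cc(Br)c(OC)cc2Br)c(O)c(Br)c1Oc1cc(Br)c(OC)cc1Br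
F9 | step 4 | 2,5-dibromo-3,6-bis(2,5-dibromo-4-hydroxyphenoxy)benzene-1,4-diol | Oc1c(Br)c(Oc2cc(Br)c(O)cc2Br)c(O)c(Br)c1Oc1cc(Br)c(O)cc1Br
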